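**Assumption:** the target has no stereocentre (it is achiral), so "single enantiomer" is read as the single geometric isomer drawn: both chain olefins E, the ring olefin cis by ring constraint. (2E,6E)-Farnesyl bromide is bought as the pure E,E isomer.

## Retrosynthetic overview

1. Callophycoic acid F ⇐ its methyl ester 9 (saponification).
2. The oxepine ring (the only ring made; the benzene ring is bought) is closed last through the aryl C9a–O1 bond: an O-nucleophile on C2 displaces a fluoride para to the ester.
3. The C2 oxygen and the ring olefin geometry (CH2O cis to CH2Ar) come from cis-1,4-hydroboration/oxidation of the 1-aryl-1,3-diene 6.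
4. 6 ⇐ Heck coupling of methyl 3-bromo-4-fluorobenzoate with (6E,10E)-β-springene 4.
5. 4 ⇐ (2E,6E)-farnesyl bromide + metalated isoprene.

## Route

**Step 1**
Reactants: 1 (2E,6E)-farnesyl bromide; 2 isoprene
Product: 4 (6E,10E)-7,11,15-trimethyl-3-methylidenehexadeca-1,6,10,14-tetraene (β-springene), via isoprenylpotassium 3 (not isolated)
Conditions: lithium 2,2,6,6-tetramethylpiperidide, KOt-Bu, 2 (3 equiv), THF/hexane, −78 °C; then 1, −78 → 0 °C
Reagents that add atoms: none
Why: Metalation of isoprene at its methyl group gives a 2-vinylallyl anion whose two CH2 termini are equivalent, so SN2 alkylation by the primary allylic bromide (allyl–allyl coupling) gives one 2-substituted butadiene and leaves both E olefins of the farnesyl unit untouched.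

**Step 2**
Reactants: 4 β-springene; 5 methyl 3-bromo-4-fluorobenzoate
Product: 6 methyl 4-fluoro-3-[(1E,6E,10E)-7,11,15-trimethyl-3-methylidenehexadeca-1,6,10,14-tetraen-1-yl]benzoate
Conditions: Pd(OAc)2 (3 mol%), P(o-tol)3 (9 mol%), Et3N (2 equiv), 4 (1.3 equiv), MeCN, 85 °C
Reagents that add atoms: none
Why: Mizoroki–Heck reaction in which arylpalladium adds to the unhindered CH=CH2 terminus of the diene and the resulting η3-allylpalladium can lose only a benzylic β-hydrogen, giving the E-styrenyl diene; the C–F bond, the ester and the trisubstituted olefins do not react.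

**Step 3**
Reactants: 6 methyl 4-fluoro-3-[(1E,6E,10E)-7,11,15-trimethyl-3-methylidenehexadeca-1,6,10,14-tetraen-1-yl]benzoate
Product: 9 methyl 3-[(3E,7E)-4,8,12-trimethyltrideca-3,7,11-trien-1-yl]-2,5-dihydro-1-benzoxepine-7-carboxylate, via allylboronate 7 (not isolated), via borate ester 8 (not isolated)
Conditions: Ni(cod)2 (5 mol%), PCy3 (5 mol%), HBpin (1.2 equiv), toluene, 23 °C; then Me3NO (3 equiv), THF, 60 °C; then CsF (4 equiv), DMF, 80 °C
Reagents that add atoms: trimethylamine N-oxide, C[N+](C)(C)[O-] (gives ring oxygen O1); pinacolborane, [H]B1OC(C)(C)C(C)(C)O1 (its boron is carried in 7 and 8, only its hydrogen stays in 9)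
Why: Proposed new method: a one-flask borylative 7-endo hydro-aryloxylation of a 1-aryl-1,3-diene, in which zerovalent nickel/PCy3 binds the s-cis diene, transfers H from HBpin to the aryl-bearing terminus and reductively eliminates C–B at the CH2 terminus of the anti-η3-allyl, so CH2B and CH2Ar end up cis (this sets the ring-olefin geometry); Me3NO then inserts oxygen into the C–B bond by a 1,2-shift with retention and without allylic transposition to give borate ester 8, and fluoride adds to boron of 8 so that the alkoxy(fluoro)borate hands its alkoxide to the para-ester-activated C–F carbon (Meisenheimer intermediate) while the expelled fluoride is trapped as [pinBF2]−; because the C–O bond is made at the aryl carbon, the allyl unit is never ionised and the five-membered ether that π-allyl or SN2' closures would give cannot form, and the low concentration of free alkoxide limits transesterification and olefin migration; the closest known reactions are nickel-catalysed Z-selective 1,4-hydroboration of 1,3-dienes and fluoride-promoted SNAr etherification of aryl fluorides with silyl ethers.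

**Step 4**
Reactants: 9 methyl 3-[(3E,7E)-4,8,12-trimethyltrideca-3,7,11-trien-1-yl]-2,5-dihydro-1-benzoxepine-7-carboxylate
Product: 10 callophycoic acid F, 3-[(3E,7E)-4,8,12-trimethyltrideca-3,7,11-trien-1-yl]-2,5-dihydro-1-benzoxepine-7-carboxylic acid
Conditions: LiOH·H2O (5 equiv), THF/MeOH/H2O (3:1:1), 40 °C; then 1 M HCl to pH 3, 0 °C
Reagents that add atoms: lithium hydroxide, [Li+].[OH-]
Why: Saponification of the methyl ester by acyl substitution; the allyl aryl ether and the skipped olefins are stable to aqueous hydroxide and to brief cold acidification, so all olefin geometries are kept.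

## Compound list

1 | (2E,6E)-farnesyl bromide, (2E,6E)-1-bromo-3,7,11-trimethyldodeca-2,6,10-triene | CC(C)=CCC/C(C)=C/CC/C(C)=C/CBr | starting material
2 | isoprene, 2-methylbuta-1,3-diene | CC(=C)C=C | starting material
3 | isoprenylpotassium, (2-methylidenebut-3-en-1-yl)potassium | C=CC(=C)C[K] | intermediate
4 | (6E,10E)-β-springene, (6E,10E)-7,11,15-trimethyl-3-methylidenehexadeca-1,6,10,14-tetraene | CC(C)=CCC/C(C)=C/CC/C(C)=C/CCC(=C)C=C | intermediate
5 | methyl 3-bromo-4-fluorobenzoate | COC(=O)c1ccc(F)c(Br)c1 | starting material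
6 | methyl 4-fluoro-3-[(1E,6E,10E)-7,11,15-trimethyl-3-methylidenehexadeca-1,6,10,14-tetraen-1-yl]benzoate | CC(C)=CCC/C(C)=C/CC/C(C)=C/CCC(=C)/C=C/c1cc(C(=O)OC)ccc1F | intermediate
7 | allylboronate, methyl 4-fluoro-3-[(2E,6E,10E)-7,11,15-trimethyl-3-[(4,4,5,5-tetramethyl-1,3,2-dioxaborolan-2-yl)methyl]hexadeca-2,6,10,14-tetraen-1-yl]benzoate (CH2B cis to CH2Ar) | CC(C)=CCC/C(C)=C/CC/C(C)=C/CC/C(CB1OC(C)(C)C(C)(C)O1)=C/Cc1cc(C(=O)OC)ccc1F | intermediate
8 | borate ester, methyl 4-fluoro-3-[(2Z,6E,10E)-7,11,15-trimethyl-3-{[(4,4,5,5-tetramethyl-1,3,2-dioxaborolan-2-yl)oxy]methyl}hexadeca-2,6,10,14-tetraen-1-yl]benzoate (CH2O cis to CH2Ar) | CC(C)=CCC/C(C)=C/CC/C(C)=C/CC/C(COB1OC(C)(C)C(C)(C)O1)=C/Cc1cc(C(=O)OC)ccc1F | intermediate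
9 | methyl 3-[(3E,7E)-4,8,12-trimethyltrideca-3,7,11-trien-1-yl]-2,5-dihydro-1-benzoxepine-7-carboxylate | CC(C)=CCC/C(C)=C/CC/C(C)=C/CCC1=CCc2cc(C(=O)OC)ccc2OC1 | intermediate
10 | callophycoic acid F, 3-[(3E,7E)-4,8,12-trimethyltrideca-3,7,11-trien-1-yl]-2,5-dihydro-1-benzoxepine-7-carboxylic acid | CC(C)=CCC/C(C)=C/CC/C(C)=C/CCC1=CCc2cc(C(=O)O)ccc2OC1 | target

## Step count and risks

Total step count: 4. Longest linear sequence: 4 (1 + 2 → 4 → 6 → 9 → 10).

The three steps most likely to fail:

**Step 3 (proposed new step).** The risks are the regio- and Z-selectivity of the hydroboration on a 1,3-disubstituted aryl diene and whether the fluoride-activated borate is nucleophilic enough for a fluoride activated only by a para ester. The fallback uses known chemistry and sets out from 6. The nickel-catalysed 1,4-hydroboration (Ni(cod)2, PCy3, HBpin, toluene, 23 °C) is run as a separate operation to allylboronate 7, which is oxidised with NaBO3·4H2O in THF/H2O, and the (Z)-allylic alcohol methyl 4-fluoro-3-[(2Z,6E,10E)-3-(hydroxymethyl)-7,11,15-trimethylhexadeca-2,6,10,14-tetraen-1-yl]benzoate F1 is isolated and purified. The ring is then closed by a classical intramolecular SNAr of the free sodium alkoxide (NaH, DMF, 0 → 60 °C, high dilution), which comes back to the route at 9.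

**Step 1.** The risks are SN2' attack or elimination of the allylic bromide by the strongly basic potassium reagent and oligomerisation of isoprene. The fallback sets out from 1 and builds the diene by metathesis instead of allyl–allyl coupling. 3-(Trimethylsilyl)prop-2-ynyllithium (from 1-(trimethylsilyl)propyne and n-BuLi, THF, −78 °C) is alkylated with 1 to give the silylalkyne trimethyl[(5E,9E)-6,10,14-trimethylpentadeca-5,9,13-trien-1-yn-1-yl]silane F2. Desilylation with K2CO3 in MeOH gives the terminal alkyne (5E,9E)-6,10,14-trimethylpentadeca-5,9,13-trien-1-yne F3. Enyne cross-metathesis of F3 with ethylene (1 atm) and second-generation Grubbs catalyst (H2IMes)(PCy3)Cl2Ru=CHPh in toluene at 60 °C comes back to the route at 4.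

**Step 2.** The risks are competing arylation at the 1,1-disubstituted diene terminus, double arylation and thermal dimerisation of the diene. The fallback sets out from 5, uses 1 as the chain source, and replaces the diene Heck reaction by carbonyl olefination, so it does not need 4. Heck reaction of 5 with methyl vinyl ketone (Pd(OAc)2, P(o-tol)3, Et3N, DMF, 100 °C) gives the enone methyl 4-fluoro-3-[(1E)-3-oxobut-1-en-1-yl]benzoate F4. Its kinetic lithium enolate (LiN(i-Pr)2, THF, −78 °C) is alkylated at the methyl carbon with 1 to give methyl 4-fluoro-3-[(1E,6E,10E)-7,11,15-trimethyl-3-oxohexadeca-1,6,10,14-tetraen-1-yl]benzoate F5. Wittig methylenation of the ketone (Ph3PCH3Br, KN(SiMe3)2, THF, −78 → 0 °C) comes back to the route at 6.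

## Further compounds

F1 | step 3 | methyl 4-fluoro-3-[(2Z,6E,10E)-3-(hydroxymethyl)-7,11,15-trimethylhexadeca-2,6,10,14-tetraen-1-yl]benzoate | CC(C)=CCC/C(C)=C/CC/C(C)=C/CC/C(CO)=C/Cc1cc(C(=O)OC)ccc1F
F2 | step 1 | trimethyl[(5E,9E)-6,10,14-trimethylpentadeca-5,9,13-trien-1-yn-1-yl]silane | CC(C)=CCC/C(C)=C/CC/C(C)=C/CCC#C[Si](C)(C)C
F3 | step 1 | (5E,9E)-6,10,14-trimethylpentadeca-5,9,13-trien-1-yne | CC(C)=CCC/C(C)=C/CC/C(C)=C/CCC#C
F4 | step 2 | methyl 4-fluoro-3-[(1E)-3-oxobut-1-en-1-yl]benzoate | COC(=O)c1ccc(F)c(/C=C/C(C)=O)c1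
F5 | step 2 | methyl 4-fluoro-3-[(1E,6E,10E)-7,11,15-trimethyl-3-oxohexadeca-1,6,10,14-tetraen-1-yl]benzoate | CC(C)=CCC/C(C)=C/CC/C(C)=C/CCC(=O)/C=C/c1cc(C(=O)OC)ccc1F
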